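**Retrosynthetic overview**
1. Target ⇐ 19 ⇐ 18: the O1 ester is put on late; C11/C12 travel as CH2OTES and are oxidised together; 6‑OH travels as its TBS ether.
2. Triol 15 ⇐ keto diester 14: ring B is closed last at C7–C8 (sulfonyl‑carbanion Michael addition, sulfinate loss); C9–H comes from kinetic protonation.
3. C9–C10 ⇐ C1(O)=C10 enolate + dimethyl acetylenedicarboxylate, anti to the C5 side chain, so the trans ring fusion is fixed before ring B exists.
4. Key bond C5–C6 ⇐ homoenolate: the metalated carbamate of (R)‑2,4,4‑trimethylcyclohex‑2‑enol attacks an aldehyde through its γ‑carbon (C5, normally the electrophilic enone β‑carbon); C1 chirality from a CBS reduction is relayed to C5 and C6.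
5. Ring order: ring A is bought (2,4,4‑trimethylcyclohex‑2‑enone); ring B is annulated onto it.

Assumption: drimane numbering is used for all intermediates (ring A = C1–C5, C10; ring B = C5–C10; C11 on C9, C12 on C8; β = face of the C10 methyl), and the Li→Ti exchange in step 3 is taken to go with inversion, as established for Hoppe's secondary allyl carbamates.

**Step 1**
Reactants: 1 2,4,4-trimethylcyclohex-2-en-1-one
Product: 2 (R)-2,4,4-trimethylcyclohex-2-en-1-ol
Conditions: (S)-Me-CBS (10 mol %), BH3·SMe2, THF, −20 °C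
Reagents that add atoms: none
Why: Corey–Bakshi–Shibata reduction, in which the trisubstituted alkene arm acts as the large group so that the (S)-oxazaborolidine gives the (R)-allylic alcohol (C1–O on the β face), the only stereocentre set by a chiral catalyst.

**Step 2**
Reactants: 2 (R)-2,4,4-trimethylcyclohex-2-en-1-ol
Product: 3 (R)-2,4,4-trimethylcyclohex-2-en-1-yl N,N-diisopropylcarbamate
Conditions: NaH, THF, 0 °C; iPr2NCOCl, reflux
Reagents that add atoms: N,N-diisopropylcarbamoyl chloride, CC(C)N(C(C)C)C(Cl)=O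
Why: O-carbamoylation of the alkoxide (acyl substitution) installs the group that directs lithiation and keeps the anion configurationally stable, without touching the stereocentre.

**Step 3**
Reactants: 3 (R)-2,4,4-trimethylcyclohex-2-en-1-yl N,N-diisopropylcarbamate; 4 (phenylsulfanyl)acetaldehyde
Product: 7 (3S)-3-[(1R)-1-hydroxy-2-(phenylsulfanyl)ethyl]-2,4,4-trimethylcyclohex-1-en-1-yl N,N-diisopropylcarbamate, via α-lithio carbamate 5 (not isolated), via allyltitanium triisopropoxide 6 (not isolated)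
Conditions: s-BuLi, TMEDA, Et2O, −78 °C; Ti(OiPr)4, −78 °C; 4, −78 → −40 °C; aq. NH4Cl
Reagents that add atoms: none
Why: Hoppe homoaldol reaction (homoenolate umpolung joining C5, the enone β-carbon, to the aldehyde carbon C6, both natural electrophiles), in which carbamate-directed deprotonation with retention, Li→Ti exchange with inversion and suprafacial γ-attack through a chair transition state place the new bond cis to the former C1–O bond (C6 β, 5α-H), while the ring-locked Z-allyl unit with CH2SPh equatorial gives the 5,6-syn adduct (the 6α-OH of the target).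

**Step 4**
Reactants: 7 (3S)-3-[(1R)-1-hydroxy-2-(phenylsulfanyl)ethyl]-2,4,4-trimethylcyclohex-1-en-1-yl N,N-diisopropylcarbamate
Product: 8 (3S)-3-[(1R)-1-(tert-butyldimethylsilyloxy)-2-(phenylsulfanyl)ethyl]-2,4,4-trimethylcyclohex-1-en-1-yl N,N-diisopropylcarbamate
Conditions: TBSOTf, 2,6-lutidine, CH2Cl2, −78 → 0 °C
Reagents that add atoms: tert-butyldimethylsilyl trifluoromethanesulfonate, CC(C)(C)[Si](C)(C)OS(=O)(=O)C(F)(F)F
Why: silyl ether formation masks the secondary 6-OH before the organolithium, base and hydride steps, and the enol carbamate is inert to these conditions.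

**Step 5**
Reactants: 8 (3S)-3-[(1R)-1-(tert-butyldimethylsilyloxy)-2-(phenylsulfanyl)ethyl]-2,4,4-trimethylcyclohex-1-en-1-yl N,N-diisopropylcarbamate; 9 dimethyl acetylenedicarboxylate
Product: 11 dimethyl (2E)-2-[(1S,6S)-6-[(1R)-1-(tert-butyldimethylsilyloxy)-2-(phenylsulfanyl)ethyl]-1,5,5-trimethyl-2-oxocyclohexyl]but-2-enedioate, via lithium enolate 10 (not isolated)
Conditions: MeLi (1.2 equiv), DME, 0 °C; 9, THF, −78 °C; AcOH, −78 °C
Reagents that add atoms: none
Why: MeLi cleaves the enol carbamate to the regiodefined C1(OLi)=C10 enolate (acyl substitution), and Michael addition to the slim sp carbon of the alkyne occurs at C10 anti to the pseudoaxial C5 side chain (axial attack), setting the quaternary centre with CH3 β and C9 α; the E/Z ratio of the new alkene is irrelevant.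

**Step 6**
Reactants: 11 dimethyl (2E)-2-[(1S,6S)-6-[(1R)-1-(tert-butyldimethylsilyloxy)-2-(phenylsulfanyl)ethyl]-1,5,5-trimethyl-2-oxocyclohexyl]but-2-enedioate
Product: 12 dimethyl (2E)-2-[(1S,6S)-6-[(1R)-1-(tert-butyldimethylsilyloxy)-2-(phenylsulfonyl)ethyl]-1,5,5-trimethyl-2-oxocyclohexyl]but-2-enedioate
Conditions: mCPBA (2.2 equiv), NaHCO3, CH2Cl2, 0 °C
Reagents that add atoms: meta-chloroperoxybenzoic acid, OOC(=O)c1cccc(Cl)c1
Why: chemoselective peracid oxidation of the sulfide to the sulfone (the electron-poor alkene and the hindered ketone do not react at 0 °C) makes C7–H acidic for the ring closure.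

**Step 7**
Reactants: 12 dimethyl (2E)-2-[(1S,6S)-6-[(1R)-1-(tert-butyldimethylsilyloxy)-2-(phenylsulfonyl)ethyl]-1,5,5-trimethyl-2-oxocyclohexyl]but-2-enedioate
Product: 14 dimethyl 6α-(tert-butyldimethylsilyloxy)-1-oxodrim-7-ene-11,12-dioate (5α-H/9α-H/10β-CH3), via cyclised 7-sulfonyl diester enolate 13 (not isolated)
Conditions: KHMDS (3.2 equiv), THF, −78 → −20 °C; re-cool to −78 °C, AcOH
Reagents that add atoms: none
Why: sulfone-mediated annulation in which the C7 α-sulfonyl carbanion adds 6-endo-trig to C8 (Michael addition; the C2 ketone enolate is a spectator because its own closure would be 5-endo), E1cB loss of benzenesulfinate gives the C7=C8 enoate, the last equivalent of base forms the C9 dienolate, and kinetic protonation from the α face, anti to the axial C10 methyl, sets 9α-H.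

**Step 8**
Reactants: 14 dimethyl 6α-(tert-butyldimethylsilyloxy)-1-oxodrim-7-ene-11,12-dioate
Product: 15 6α-(tert-butyldimethylsilyloxy)drim-7-ene-1β,11,12-triol
Conditions: LiAlH4, THF, −20 → 0 °C; Rochelle salt work-up
Reagents that add atoms: none
Why: hydride reduction takes both esters to primary alcohols and attacks the C1 ketone axially from the α face (the equatorial trajectory is blocked by the axial C10 methyl), giving the equatorial 1β-alcohol.

**Step 9**
Reactants: 15 6α-(tert-butyldimethylsilyloxy)drim-7-ene-1β,11,12-triol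
Product: 16 6α-(tert-butyldimethylsilyloxy)-11,12-bis(triethylsilyloxy)drim-7-en-1β-ol
Conditions: TESCl (2.2 equiv), imidazole, CH2Cl2, −20 °C
Reagents that add atoms: chlorotriethylsilane, CC[Si](Cl)(CC)CC
Why: selective silylation, since the two primary hydroxyls react far faster than the hindered secondary 1β-OH next to the quaternary C10.

**Step 10**
Reactants: 16 6α-(tert-butyldimethylsilyloxy)-11,12-bis(triethylsilyloxy)drim-7-en-1β-ol; 17 (E)-3-(4-methoxyphenyl)prop-2-enoyl chloride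
Product: 18 6α-(tert-butyldimethylsilyloxy)-11,12-bis(triethylsilyloxy)drim-7-en-1β-yl (E)-4-methoxycinnamate
Conditions: Et3N, DMAP, CH2Cl2, 0 → 40 °C
Reagents that add atoms: none
Why: DMAP-catalysed acylation (nucleophilic catalysis) of the only free alcohol, with retention at C1.

**Step 11**
Reactants: 18 6α-(tert-butyldimethylsilyloxy)-11,12-bis(triethylsilyloxy)drim-7-en-1β-yl (E)-4-methoxycinnamate
Product: 19 6α-(tert-butyldimethylsilyloxy)-1β-[(E)-4-methoxycinnamoyloxy]drim-7-ene-11,12-dial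
Conditions: (COCl)2, DMSO, CH2Cl2, −78 → −30 °C; Et3N, −78 → 0 °C
Reagents that add atoms: none
Why: Swern oxidation applied directly to primary triethylsilyl ethers, in which chlorodimethylsulfonium chloride cleaves the unhindered primary Si–O bonds to alkoxysulfonium salts that collapse to the aldehydes with Et3N, while the secondary TBS ether and the ester survive and the cold work-up does not epimerise C9.

**Step 12**
Reactants: 19 6α-(tert-butyldimethylsilyloxy)-1β-[(E)-4-methoxycinnamoyloxy]drim-7-ene-11,12-dial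
Product: 20 (1R,5S,6S,9R,10S)-6α-hydroxy-1β-[(E)-4-methoxycinnamoyloxy]drim-7-ene-11,12-dial (target)
Conditions: HF·pyridine, THF, 0 °C → rt
Reagents that add atoms: none
Why: fluoride-mediated desilylation under buffered acidic conditions removes the TBS group without touching the base-sensitive 1,4-dialdehyde, the ester or C9.

**Compound list**
1 | 2,4,4-trimethylcyclohex-2-en-1-one | CC1=CC(C)(C)CCC1=O | starting material
2 | (R)-2,4,4-trimethylcyclohex-2-en-1-ol | O[C@@H]1CCC(C)(C)C=C1C | intermediate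
3 | (R)-2,4,4-trimethylcyclohex-2-en-1-yl N,N-diisopropylcarbamate | CC(C)N(C(C)C)C(=O)O[C@@H]1CCC(C)(C)C=C1C | intermediate
4 | (phenylsulfanyl)acetaldehyde | O=CCSc1ccccc1 | starting material
5 | α-lithio carbamate (Li at C1 in place of H, retention; TMEDA complex; not isolated) | CC(C)N(C(C)C)C(=O)O[C@]1([Li])CCC(C)(C)C=C1C | intermediate
6 | allyltitanium triisopropoxide (Ti at C1 after inversion, β face; not isolated) | CC(C)N(C(C)C)C(=O)O[C@@]1([Ti](OC(C)C)(OC(C)C)OC(C)C)CCC(C)(C)C=C1C | intermediate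
7 | (3S)-3-[(1R)-1-hydroxy-2-(phenylsulfanyl)ethyl]-2,4,4-trimethylcyclohex-1-en-1-yl N,N-diisopropylcarbamate (drimane C5 α-H, C6 as in the target) | CC(C)N(C(C)C)C(=O)OC1=C(C)[C@@H]([C@@H](O)CSc2ccccc2)C(C)(C)CC1 | intermediate
8 | (3S)-3-[(1R)-1-(tert-butyldimethylsilyloxy)-2-(phenylsulfanyl)ethyl]-2,4,4-trimethylcyclohex-1-en-1-yl N,N-diisopropylcarbamate | CC(C)N(C(C)C)C(=O)OC1=C(C)[C@@H]([C@@H](O[Si](C)(C)C(C)(C)C)CSc2ccccc2)C(C)(C)CC1 | intermediate
9 | dimethyl acetylenedicarboxylate (dimethyl but-2-ynedioate) | COC(=O)C#CC(=O)OC | starting material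
10 | lithium enolate, C1(OLi)=C10, of the ketone corresponding to 8 (not isolated) | [Li]OC1=C(C)[C@@H]([C@@H](O[Si](C)(C)C(C)(C)C)CSc2ccccc2)C(C)(C)CC1 | intermediate
11 | dimethyl (2E)-2-[(1S,6S)-6-[(1R)-1-(tert-butyldimethylsilyloxy)-2-(phenylsulfanyl)ethyl]-1,5,5-trimethyl-2-oxocyclohexyl]but-2-enedioate (E shown; Z isomer also usable) | O=C1CCC(C)(C)[C@H]([C@@H](O[Si](C)(C)C(C)(C)C)CSc2ccccc2)[C@@]1(C)/C(C(=O)OC)=C\C(=O)OC | intermediate
12 | dimethyl (2E)-2-[(1S,6S)-6-[(1R)-1-(tert-butyldimethylsilyloxy)-2-(phenylsulfonyl)ethyl]-1,5,5-trimethyl-2-oxocyclohexyl]but-2-enedioate | O=C1CCC(C)(C)[C@H]([C@@H](O[Si](C)(C)C(C)(C)C)CS(=O)(=O)c2ccccc2)[C@@]1(C)/C(C(=O)OC)=C\C(=O)OC | intermediate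
13 | cyclised 7-(phenylsulfonyl) 11,12-diester (formed as its potassium C9 ester enolate, drawn neutral; C7, C8 and C9 not defined; not isolated) | O=C1CCC(C)(C)[C@@H]2[C@@H](O[Si](C)(C)C(C)(C)C)C(S(=O)(=O)c3ccccc3)C(C(=O)OC)C(C(=O)OC)[C@@]12C | intermediate
14 | dimethyl 6α-(tert-butyldimethylsilyloxy)-1-oxodrim-7-ene-11,12-dioate (5α-H, 9α-H, 10β-CH3) | O=C1CCC(C)(C)[C@@H]2[C@@H](O[Si](C)(C)C(C)(C)C)C=C(C(=O)OC)[C@H](C(=O)OC)[C@@]12C | intermediate
15 | 6α-(tert-butyldimethylsilyloxy)drim-7-ene-1β,11,12-triol | O[C@@H]1CCC(C)(C)[C@@H]2[C@@H](O[Si](C)(C)C(C)(C)C)C=C(CO)[C@H](CO)[C@@]12C | intermediate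
16 | 6α-(tert-butyldimethylsilyloxy)-11,12-bis(triethylsilyloxy)drim-7-en-1β-ol | O[C@@H]1CCC(C)(C)[C@@H]2[C@@H](O[Si](C)(C)C(C)(C)C)C=C(CO[Si](CC)(CC)CC)[C@H](CO[Si](CC)(CC)CC)[C@@]12C | intermediate
17 | (E)-3-(4-methoxyphenyl)prop-2-enoyl chloride (4-methoxycinnamoyl chloride) | COc1ccc(/C=C/C(Cl)=O)cc1 | starting material
18 | 6α-(tert-butyldimethylsilyloxy)-11,12-bis(triethylsilyloxy)drim-7-en-1β-yl (E)-4-methoxycinnamate | COc1ccc(/C=C/C(=O)O[C@@H]2CCC(C)(C)[C@@H]3[C@@H](O[Si](C)(C)C(C)(C)C)C=C(CO[Si](CC)(CC)CC)[C@H](CO[Si](CC)(CC)CC)[C@@]23C)cc1 | intermediate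
19 | 6α-(tert-butyldimethylsilyloxy)-1β-[(E)-4-methoxycinnamoyloxy]drim-7-ene-11,12-dial | COc1ccc(/C=C/C(=O)O[C@@H]2CCC(C)(C)[C@@H]3[C@@H](O[Si](C)(C)C(C)(C)C)C=C(C=O)[C@H](C=O)[C@@]23C)cc1 | intermediate
20 | (1R,5S,6S,9R,10S)-6α-hydroxy-1β-[(E)-4-methoxycinnamoyloxy]drim-7-ene-11,12-dial (CNP0283080.1) | COc1ccc(/C=C/C(=O)O[C@@H]2CCC(C)(C)[C@@H]3[C@@H](O)C=C(C=O)[C@H](C=O)[C@@]23C)cc1 | target

**Totals**
Total step count: 12. Longest linear sequence: 12 steps (1 → 20); 4, 9 and 17 are bought.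

**Steps most likely to fail**

Step 3. The aldehyde must attack the γ-carbon C5, which sits next to the gem-dimethyl carbon, and the facial outcome rests on the retention/inversion/suprafacial course; if the sense of induction on 7 turned out reversed, (R)-CBS would be used in step 1. Fallback, setting out from 2 and returning at 10: the C1→C5 chirality transfer is done by a sigmatropic shift instead. Alcohol 2 is esterified with (tert-butyldimethylsilyloxy)acetic acid (DCC, DMAP) to the glycolate ester F1. Ireland–Claisen rearrangement (LiHMDS, TMSCl, THF, −78 °C → rt) gives the α-silyloxy acid F2, with the C5–C6 bond cis to the former C1–O bond and the C6 configuration controlled by the enolate geometry. LiAlH4 gives the primary alcohol F3, and PhSSPh/Bu3P the sulfide F4. Hydroboration of the C1=C10 alkene (BH3·THF, then Me3NO) gives the cyclohexanol F5, and Swern oxidation the ketone F6. Equilibrating deprotonation (Ph3CLi, DME) then gives the more substituted lithium enolate 10.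

Step 5. A hindered tetrasubstituted enolate must add to the alkyne; the vinyl anion formed can attack the C1 ketone, and the α-face approach is 1,3-related to a C4 methyl. Fallback, setting out from 10 and returning at 11: the C9–C10 bond is made by an aldol reaction and the alkene by olefination. Enolate 10 is added to methyl glyoxylate (THF, −78 °C) to give the β-hydroxy ester F7. Swern oxidation gives the α-keto ester F8. Wittig reaction with Ph3P=CHCO2Me (toluene, 80 °C) gives 11 as an E/Z mixture.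

Step 7. The C7 carbanion can lose silanolate (giving a vinyl sulfone) instead of cyclising, and the three-equivalent base sequence must end in a clean kinetic protonation. Fallback, setting out from 3 and returning at 14: ring B is closed by metathesis instead. Carbamate 3 is lithiated and titanated as in step 3 and added to acrolein to give the vinyl carbinol F9. TBSOTf/2,6-lutidine gives the silyl ether F10. MeLi followed by the DABCO salt of dimethyl 2-(bromomethyl)fumarate gives, by SN2′ attack of the C10 enolate, the itaconate F11 as C9 epimers. Ring-closing metathesis (Grubbs II, CH2Cl2, 40 °C) forms C7=C8 and gives 14 together with its C9 epimer F12. LDA (2.2 equiv) then AcOH at −78 °C converts F12 into 14.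

**Further compounds**
F1 | step 3 | (R)-2,4,4-trimethylcyclohex-2-en-1-yl (tert-butyldimethylsilyloxy)acetate | CC(C)(C)[Si](C)(C)OCC(=O)O[C@@H]1CCC(C)(C)C=C1C
F2 | step 3 | 2-(tert-butyldimethylsilyloxy)-2-(2,6,6-trimethylcyclohex-2-en-1-yl)acetic acid, C5 and C6 configured as in 7 | CC1=CCCC(C)(C)[C@@H]1[C@@H](O[Si](C)(C)C(C)(C)C)C(=O)O
F3 | step 3 | 2-(tert-butyldimethylsilyloxy)-2-(2,6,6-trimethylcyclohex-2-en-1-yl)ethanol, C5 and C6 as in 7 | CC1=CCCC(C)(C)[C@@H]1[C@@H](O[Si](C)(C)C(C)(C)C)CO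
F4 | step 3 | tert-butyldimethylsilyl ether of 2-(phenylsulfanyl)-1-(2,6,6-trimethylcyclohex-2-en-1-yl)ethanol, C5 and C6 as in 7 | CC1=CCCC(C)(C)[C@@H]1[C@@H](O[Si](C)(C)C(C)(C)C)CSc2ccccc2
F5 | step 3 | 3-[1-(tert-butyldimethylsilyloxy)-2-(phenylsulfanyl)ethyl]-2,4,4-trimethylcyclohexan-1-ol, C5 and C6 as in 7, C1 and C10 as formed | CC1C(O)CCC(C)(C)[C@@H]1[C@@H](O[Si](C)(C)C(C)(C)C)CSc2ccccc2
F6 | step 3 | 3-[1-(tert-butyldimethylsilyloxy)-2-(phenylsulfanyl)ethyl]-2,4,4-trimethylcyclohexan-1-one, C5 and C6 as in 7, C10 epimers | CC1C(=O)CCC(C)(C)[C@@H]1[C@@H](O[Si](C)(C)C(C)(C)C)CSc2ccccc2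
F7 | step 5 | methyl 2-hydroxy-2-[(1S,6S)-6-[(1R)-1-(tert-butyldimethylsilyloxy)-2-(phenylsulfanyl)ethyl]-1,5,5-trimethyl-2-oxocyclohexyl]acetate, carbinol epimers | O=C1CCC(C)(C)[C@H]([C@@H](O[Si](C)(C)C(C)(C)C)CSc2ccccc2)[C@@]1(C)C(O)C(=O)OC
F8 | step 5 | methyl 2-oxo-2-[(1R,6S)-6-[(1R)-1-(tert-butyldimethylsilyloxy)-2-(phenylsulfanyl)ethyl]-1,5,5-trimethyl-2-oxocyclohexyl]acetate | O=C1CCC(C)(C)[C@H]([C@@H](O[Si](C)(C)C(C)(C)C)CSc2ccccc2)[C@@]1(C)C(=O)C(=O)OC
F9 | step 7 | 3-(1-hydroxyprop-2-en-1-yl)-2,4,4-trimethylcyclohex-1-en-1-yl N,N-diisopropylcarbamate, C5 and C6 as in 7 | CC(C)N(C(C)C)C(=O)OC1=C(C)[C@@H]([C@@H](O)C=C)C(C)(C)CC1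
F10 | step 7 | 3-[1-(tert-butyldimethylsilyloxy)prop-2-en-1-yl]-2,4,4-trimethylcyclohex-1-en-1-yl N,N-diisopropylcarbamate, C5 and C6 as in 7 | CC(C)N(C(C)C)C(=O)OC1=C(C)[C@@H]([C@@H](O[Si](C)(C)C(C)(C)C)C=C)C(C)(C)CC1
F11 | step 7 | dimethyl 2-{6-[1-(tert-butyldimethylsilyloxy)prop-2-en-1-yl]-1,5,5-trimethyl-2-oxocyclohexyl}-3-methylenebutanedioate, C5, C6 and C10 as in 14, C9 epimers | O=C1CCC(C)(C)[C@H]([C@@H](O[Si](C)(C)C(C)(C)C)C=C)[C@@]1(C)C(C(=O)OC)C(=C)C(=O)OC
F12 | step 7 | dimethyl 6α-(tert-butyldimethylsilyloxy)-1-oxo-9-epi-drim-7-ene-11,12-dioate (9β-H) | O=C1CCC(C)(C)[C@@H]2[C@@H](O[Si](C)(C)C(C)(C)C)C=C(C(=O)OC)[C@@H](C(=O)OC)[C@@]12C
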